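**Plan**
- Retrosynthesis: cut the ferulate ester C–O bond, return the C3=C4 alkene to a chroman, then cut the benzo ring at C4a–C5 and C6–C7 into but-3-yn-2-one and a vinylketene acetal diene (C4a=C8a–C8=C7) carried on a dihydropyran.
- The dihydropyran is traced back through a δ-lactone to (S)-2-methylglycidol, an allyl unit and methyl acetate.
- Enabling feature: the benzo ring C4a–C5–C6–C7–C8–C8a bears O1 on C8a, OH on C7 and acetyl on C6. A 1,1,3-trioxygenated diene plus an ynone delivers exactly this pattern, so the hindered tertiary alkyl aryl ether O1–C8a is never made on an arene.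
- Forward order: oxane ring (lactone), two-carbon extension to a cyclic β-alkoxyacrylate and its dienyl ketene acetal, benzene ring by cycloaddition–aromatisation, C3=C4 alkene, ester side chain.
- Stereochemistry: the only stereocentre, C2 (R), is the quaternary carbon of (S)-2-methylglycidol; none of its four bonds is broken anywhere in the route.

Key step: step 8

Remark: chromene numbering (O1, C2, C3, C4, C4a, C5–C8, C8a) is used for the core from the first step on. The ketene acetal is chosen as the mixed methyl trimethylsilyl acetal because it comes directly from the methyl ester; it is expected as a mixture of geometric isomers at its C=C bond, which is immaterial because that carbon becomes aromatic C7. TBDPS = tert-butyldiphenylsilyl, TBS = tert-butyldimethylsilyl.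

**Route**

Step 1
Reactants: 1 (S)-2-methylglycidol
Product: 2 (R)-tert-butyl[(2-methyloxiran-2-yl)methoxy]diphenylsilane
Conditions: TBDPSCl (1.1 equiv), imidazole (2 equiv), CH2Cl2, 0 °C → rt
Reagents that add atoms: tert-butyl(chloro)diphenylsilane, CC(C)(C)[Si](Cl)(c1ccccc1)c1ccccc1
Why: Imidazole-promoted silylation of a primary alcohol leaves the epoxide and its quaternary carbon untouched (the descriptor changes from S to R only because the silyl ether changes the priority order), and the TBDPS ether is chosen to survive amide bases, dilute acid and DDQ later.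

Step 2
Reactants: 2 (R)-tert-butyl[(2-methyloxiran-2-yl)methoxy]diphenylsilane; 3 allylmagnesium bromide
Product: 4 (2R)-1-[(tert-butyldiphenylsilyl)oxy]-2-methylhex-5-en-2-ol
Conditions: 3 (1.5 equiv), CuI (0.1 equiv), THF, −30 → 0 °C
Reagents that add atoms: none
Why: Copper-catalysed Grignard opening of a 2,2-disubstituted epoxide is an SN2 attack at the unsubstituted CH2, so the C–O bond at the quaternary carbon is not broken and its configuration is carried over unchanged.

Step 3
Reactants: 4 (2R)-1-[(tert-butyldiphenylsilyl)oxy]-2-methylhex-5-en-2-ol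
Product: 6 (5R)-6-[(tert-butyldiphenylsilyl)oxy]-5-methylhexane-1,5-diol, via B-alkyl-9-BBN adduct 5 (not isolated)
Conditions: 9-BBN (2.2 equiv), THF, 0 °C → rt; then 3 M NaOH, 30% H2O2, 0 °C → rt
Reagents that add atoms: hydrogen peroxide, OO
Why: Hydroboration–oxidation of the terminal alkene with the bulky borane places the hydroxyl on the terminal carbon, the excess reagent allowing for slow reaction with the tertiary hydroxyl.

Step 4
Reactants: 6 (5R)-6-[(tert-butyldiphenylsilyl)oxy]-5-methylhexane-1,5-diol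
Product: 8 (6R)-6-{[(tert-butyldiphenylsilyl)oxy]methyl}-6-methyloxan-2-one, via lactol 7 (not isolated)
Conditions: TEMPO (0.2 equiv), PhI(OAc)2 (2.5 equiv), CH2Cl2, rt
Reagents that add atoms: none
Why: Oxoammonium-mediated oxidative lactonisation of a 1,5-diol: only the primary alcohol is oxidised, the hydroxy aldehyde closes onto the tertiary hydroxyl, and the lactol is oxidised on to the δ-lactone.

Step 5
Reactants: 8 (6R)-6-{[(tert-butyldiphenylsilyl)oxy]methyl}-6-methyloxan-2-one; 9 methyl acetate
Product: 10 methyl 2-[(6R)-6-{[(tert-butyldiphenylsilyl)oxy]methyl}-2-hydroxy-6-methyloxan-2-yl]acetate (mixture at the hemiketal carbon)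
Conditions: LiN(iPr)2 (2.6 equiv), 9 (2.5 equiv), THF, −78 °C; then 8, −78 °C; AcOH quench at −78 °C
Reagents that add atoms: none
Why: Claisen-type addition of an ester lithium enolate to a lactone carbonyl stops at the tetrahedral lithium hemiketal at low temperature, which on protonation gives the cyclic hemiketal form of the δ-hydroxy-β-keto ester.

Step 6
Reactants: 10 methyl 2-[(6R)-6-{[(tert-butyldiphenylsilyl)oxy]methyl}-2-hydroxy-6-methyloxan-2-yl]acetate
Product: 11 methyl (2E)-2-[(6R)-6-{[(tert-butyldiphenylsilyl)oxy]methyl}-6-methyloxan-2-ylidene]acetate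
Conditions: TsOH·H2O (0.05 equiv), PhMe, 4 Å molecular sieves, 80 °C
Reagents that add atoms: none
Why: Acid-catalysed dehydration through the cyclic oxocarbenium ion and loss of the acidic α-proton gives the conjugated exocyclic β-alkoxyacrylate, and under these equilibrating conditions the isomer with the ring oxygen trans to the ester (E), as in 3-alkoxycrotonates, should prevail.

Step 7
Reactants: 11 methyl (2E)-2-[(6R)-6-{[(tert-butyldiphenylsilyl)oxy]methyl}-6-methyloxan-2-ylidene]acetate
Product: 13 tert-butyl({(2R)-6-[2-methoxy-2-(trimethylsilyloxy)ethenyl]-2-methyl-3,4-dihydro-2H-pyran-2-yl}methoxy)diphenylsilane, via lithium dienolate 12 (not isolated)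
Conditions: LiN(iPr)2 (1.2 equiv), THF, −78 °C; then Me3SiCl (1.5 equiv), −78 °C → rt; pentane, filtration under Ar; used crude at once
Reagents that add atoms: chlorotrimethylsilane, C[Si](C)(C)Cl
Why: γ-Deprotonation of a β-alkoxyacrylate at the CH2 cis to the ester and O-silylation of the extended enolate is the standard preparation of 1-methoxy-1-silyloxy-3-alkoxybuta-1,3-dienes, and any endocyclic alkene isomer of 11 would converge on the same dienolate.

Step 8
Reactants: 13 tert-butyl({(2R)-6-[2-methoxy-2-(trimethylsilyloxy)ethenyl]-2-methyl-3,4-dihydro-2H-pyran-2-yl}methoxy)diphenylsilane; 14 but-3-yn-2-one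
Product: 17 1-[(2R)-2-{[(tert-butyldiphenylsilyl)oxy]methyl}-7-hydroxy-2-methyl-3,4-dihydro-2H-chromen-6-yl]ethan-1-one, via mixed-ketal cycloadduct 15 (not isolated), via aryl trimethylsilyl ether 16 (not isolated)
Conditions: 14 (2 equiv), PhMe, −40 °C → rt; then 1 M HCl, THF, 0 °C
Reagents that add atoms: none
Why: Diels–Alder cycloaddition–aromatisation of a vinylketene acetal with an acetylenic ketone: the diene C4a=C8a–C8=C7, pushed by O1 on C8a and two oxygens on C7, is most nucleophilic at C4a, which bonds to the unsubstituted β-carbon of the ynone (C4a–C5), while the ketene acetal carbon C7 bonds to the acetyl-bearing α-carbon (C6–C7), either in a concerted asynchronous [4+2] event or by vinylogous Mukaiyama–Michael addition followed by attack of the allenolate carbon on the silylated ester carbon. The closest known reaction type is the addition of 1-alkoxy-1-silyloxy-3-alkoxybuta-1,3-dienes to propiolates, ynones and halo-quinones, which gives resorcinol derivatives with the oxygenated carbon next to the acyl-bearing carbon. The only ring closed is the six-membered carbocycle, by [4+2] combination of the four diene carbons with the two alkyne carbons (a 6-exo-trig enolate-to-oxocarbenium closure in the stepwise picture). The two sp3 centres of cycloadduct 15 (C4a and C7) are transient and become aromatic carbons, so no new stereocentre has to be controlled, and C2, remote from the bond-forming carbons, is a spectator. The selectivities needed are the regiochemistry, secured by the matched polarity of diene and ynone, and the direction of aromatisation: the doubly allylic mixed ketal at C7 loses methanol together with H–C4a and the aryl silyl ether 16 is hydrolysed by the dilute acid, so the hydrogen-bonded 7-hydroxy-6-acetyl arene and not a 7-methyl ether should result.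

Step 9
Reactants: 17 1-[(2R)-2-{[(tert-butyldiphenylsilyl)oxy]methyl}-7-hydroxy-2-methyl-3,4-dihydro-2H-chromen-6-yl]ethan-1-one
Product: 18 1-[(2R)-2-{[(tert-butyldiphenylsilyl)oxy]methyl}-7-hydroxy-2-methyl-2H-chromen-6-yl]ethan-1-one
Conditions: DDQ (1.5 equiv), 1,4-dioxane, 80 °C, exclusion of light
Reagents that add atoms: none
Why: DDQ dehydrogenation of a chroman to a 2H-chromene proceeds by hydride abstraction from benzylic C4 (cation stabilised by the para C7 hydroxyl and by O1) and loss of a proton from C3, the quaternary C2 leaving C3–C4 as the only place for the alkene; moderate temperature and darkness guard against electrocyclic opening of the chromene, which would erode C2.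

Step 10
Reactants: 18 1-[(2R)-2-{[(tert-butyldiphenylsilyl)oxy]methyl}-7-hydroxy-2-methyl-2H-chromen-6-yl]ethan-1-one
Product: 19 1-[(2R)-7-hydroxy-2-(hydroxymethyl)-2-methyl-2H-chromen-6-yl]ethan-1-one
Conditions: Bu4NF (1.5 equiv), THF, 0 °C → rt, dark
Reagents that add atoms: none
Why: Fluoride-mediated cleavage of the silyl ether is driven by the Si–F bond and touches neither the chromene nor the aryl ketone.

Step 11
Reactants: 20 ferulic acid
Product: 22 (2E)-3-{4-[(tert-butyldimethylsilyl)oxy]-3-methoxyphenyl}prop-2-enoic acid, via bis-silyl derivative 21 (not isolated)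
Conditions: TBSCl (2.3 equiv), imidazole (4 equiv), DMF, rt; then AcOH–THF–H2O, rt
Reagents that add atoms: tert-butyl(chloro)dimethylsilane, CC(C)(C)[Si](C)(C)Cl
Why: Exhaustive silylation followed by selective hydrolysis of the far more labile silyl ester is the standard protection of hydroxycinnamic acids and leaves the aryl silyl ether and the E alkene intact.

Step 12
Reactants: 19 1-[(2R)-7-hydroxy-2-(hydroxymethyl)-2-methyl-2H-chromen-6-yl]ethan-1-one; 22 (2E)-3-{4-[(tert-butyldimethylsilyl)oxy]-3-methoxyphenyl}prop-2-enoic acid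
Product: 23 [(2R)-6-acetyl-7-hydroxy-2-methyl-2H-chromen-2-yl]methyl (2E)-3-{4-[(tert-butyldimethylsilyl)oxy]-3-methoxyphenyl}prop-2-enoate
Conditions: 22 (1.1 equiv), DCC (1.2 equiv), DMAP (0.1 equiv), CH2Cl2, 0 °C → rt, dark
Reagents that add atoms: none
Why: Steglich esterification should acylate the primary alcohol in preference to the C7 hydroxyl, which is hydrogen-bonded to the C6 acetyl carbonyl and thereby deactivated, and no stereocentre is at risk because C2 bears no hydrogen.

Step 13
Reactants: 23 [(2R)-6-acetyl-7-hydroxy-2-methyl-2H-chromen-2-yl]methyl (2E)-3-{4-[(tert-butyldimethylsilyl)oxy]-3-methoxyphenyl}prop-2-enoate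
Product: 24 [(2R)-6-acetyl-7-hydroxy-2-methyl-2H-chromen-2-yl]methyl (2E)-3-(4-hydroxy-3-methoxyphenyl)prop-2-enoate (CNP0375196.1)
Conditions: Bu4NF (1.1 equiv), AcOH (1.1 equiv), THF, 0 °C, dark
Reagents that add atoms: none
Why: Aryl silyl ethers are cleaved rapidly by fluoride at 0 °C, and buffering with acetic acid keeps the medium non-basic so that the cinnamate ester and the chromene are not touched.

**Compound list**

1 | (S)-2-methylglycidol | OC[C@@]1(C)CO1 | starting material
2 | (R)-tert-butyl[(2-methyloxiran-2-yl)methoxy]diphenylsilane | CC(C)(C)[Si](c1ccccc1)(c1ccccc1)OC[C@@]1(C)CO1 | intermediate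
3 | allylmagnesium bromide | C=CC[Mg]Br | starting material
4 | (2R)-1-[(tert-butyldiphenylsilyl)oxy]-2-methylhex-5-en-2-ol | CC(C)(C)[Si](c1ccccc1)(c1ccccc1)OC[C@@](O)(C)CCC=C | intermediate
5 | (2R)-6-(9-borabicyclo[3.3.1]nonan-9-yl)-1-[(tert-butyldiphenylsilyl)oxy]-2-methylhexan-2-ol (drawn with the free tertiary hydroxyl) | CC(C)(C)[Si](c1ccccc1)(c1ccccc1)OC[C@@](O)(C)CCCCB1C2CCCC1CCC2 | intermediate
6 | (5R)-6-[(tert-butyldiphenylsilyl)oxy]-5-methylhexane-1,5-diol | CC(C)(C)[Si](c1ccccc1)(c1ccccc1)OC[C@@](O)(C)CCCCO | intermediate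
7 | (6R)-6-{[(tert-butyldiphenylsilyl)oxy]methyl}-6-methyloxan-2-ol (both anomers) | CC(C)(C)[Si](c1ccccc1)(c1ccccc1)OC[C@@]1(C)CCCC(O)O1 | intermediate
8 | (6R)-6-{[(tert-butyldiphenylsilyl)oxy]methyl}-6-methyloxan-2-one | CC(C)(C)[Si](c1ccccc1)(c1ccccc1)OC[C@@]1(C)CCCC(=O)O1 | intermediate
9 | methyl acetate | CC(=O)OC | starting material
10 | methyl 2-[(6R)-6-{[(tert-butyldiphenylsilyl)oxy]methyl}-2-hydroxy-6-methyloxan-2-yl]acetate (mixture at the hemiketal carbon) | CC(C)(C)[Si](c1ccccc1)(c1ccccc1)OC[C@@]1(C)CCCC(O)(CC(=O)OC)O1 | intermediate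
11 | methyl (2E)-2-[(6R)-6-{[(tert-butyldiphenylsilyl)oxy]methyl}-6-methyloxan-2-ylidene]acetate | CC(C)(C)[Si](c1ccccc1)(c1ccccc1)OC[C@@]1(C)CCC/C(=C\C(=O)OC)O1 | intermediate
12 | lithium 2-[(2R)-2-{[(tert-butyldiphenylsilyl)oxy]methyl}-2-methyl-3,4-dihydro-2H-pyran-6-yl]-1-methoxyethen-1-olate (enolate geometry undefined) | [Li+].CC(C)(C)[Si](c1ccccc1)(c1ccccc1)OC[C@@]1(C)CCC=C(C=C([O-])OC)O1 | intermediate
13 | tert-butyl({(2R)-6-[2-methoxy-2-(trimethylsilyloxy)ethenyl]-2-methyl-3,4-dihydro-2H-pyran-2-yl}methoxy)diphenylsilane (geometric mixture at the ketene acetal) | CC(C)(C)[Si](c1ccccc1)(c1ccccc1)OC[C@@]1(C)CCC=C(C=C(OC)O[Si](C)(C)C)O1 | intermediate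
14 | but-3-yn-2-one | CC(=O)C#C | starting material
15 | 1-[(2R)-2-{[(tert-butyldiphenylsilyl)oxy]methyl}-7-methoxy-2-methyl-7-(trimethylsilyloxy)-3,4,4a,7-tetrahydro-2H-chromen-6-yl]ethan-1-one (mixture at C4a and C7) | CC(C)(C)[Si](c1ccccc1)(c1ccccc1)OC[C@@]1(C)CCC2C=C(C(C)=O)C(OC)(O[Si](C)(C)C)C=C2O1 | intermediate
16 | 1-[(2R)-2-{[(tert-butyldiphenylsilyl)oxy]methyl}-2-methyl-7-(trimethylsilyloxy)-3,4-dihydro-2H-chromen-6-yl]ethan-1-one | CC(C)(C)[Si](c1ccccc1)(c1ccccc1)OC[C@@]1(C)CCc2cc(C(C)=O)c(O[Si](C)(C)C)cc2O1 | intermediate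
17 | 1-[(2R)-2-{[(tert-butyldiphenylsilyl)oxy]methyl}-7-hydroxy-2-methyl-3,4-dihydro-2H-chromen-6-yl]ethan-1-one | CC(C)(C)[Si](c1ccccc1)(c1ccccc1)OC[C@@]1(C)CCc2cc(C(C)=O)c(O)cc2O1 | intermediate
18 | 1-[(2R)-2-{[(tert-butyldiphenylsilyl)oxy]methyl}-7-hydroxy-2-methyl-2H-chromen-6-yl]ethan-1-one | CC(C)(C)[Si](c1ccccc1)(c1ccccc1)OC[C@@]1(C)C=Cc2cc(C(C)=O)c(O)cc2O1 | intermediate
19 | 1-[(2R)-7-hydroxy-2-(hydroxymethyl)-2-methyl-2H-chromen-6-yl]ethan-1-one | OC[C@@]1(C)C=Cc2cc(C(C)=O)c(O)cc2O1 | intermediate
20 | ferulic acid | COc1cc(/C=C/C(=O)O)ccc1O | starting material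
21 | tert-butyldimethylsilyl (2E)-3-{4-[(tert-butyldimethylsilyl)oxy]-3-methoxyphenyl}prop-2-enoate | COc1cc(/C=C/C(=O)O[Si](C)(C)C(C)(C)C)ccc1O[Si](C)(C)C(C)(C)C | intermediate
22 | (2E)-3-{4-[(tert-butyldimethylsilyl)oxy]-3-methoxyphenyl}prop-2-enoic acid | COc1cc(/C=C/C(=O)O)ccc1O[Si](C)(C)C(C)(C)C | intermediate
23 | [(2R)-6-acetyl-7-hydroxy-2-methyl-2H-chromen-2-yl]methyl (2E)-3-{4-[(tert-butyldimethylsilyl)oxy]-3-methoxyphenyl}prop-2-enoate | COc1cc(/C=C/C(=O)OC[C@@]2(C)C=Cc3cc(C(C)=O)c(O)cc3O2)ccc1O[Si](C)(C)C(C)(C)C | intermediate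
24 | [(2R)-6-acetyl-7-hydroxy-2-methyl-2H-chromen-2-yl]methyl (2E)-3-(4-hydroxy-3-methoxyphenyl)prop-2-enoate | COc1cc(/C=C/C(=O)OC[C@@]2(C)C=Cc3cc(C(C)=O)c(O)cc3O2)ccc1O | target

**Step count and risks**

Total step count: 13. Longest linear sequence: 12 (steps 1–10, 12 and 13); step 11 is a one-step side branch.

Steps most likely to fail:

1. Step 8. The ynone may be consumed by oligomerisation under the influence of the nucleophilic ketene acetal, the reaction may stop after conjugate addition without ring closure, or the diene may be protodesilylated back to 11 before it reacts. Fallback: setting out again from 13, methyl propiolate (PhMe, rt → 60 °C, then 1 M HCl–THF), a sturdier acetylenic dienophile of the same polarity, should form the same C4a–C5 and C6–C7 bonds and give methyl (2R)-2-{[(tert-butyldiphenylsilyl)oxy]methyl}-7-hydroxy-2-methyl-3,4-dihydro-2H-chromene-6-carboxylate F1. Treatment with MeNH(OMe)·HCl and iPrMgCl (THF, −20 °C) would convert the ester into (2R)-2-{[(tert-butyldiphenylsilyl)oxy]methyl}-7-hydroxy-N-methoxy-N,2-dimethyl-3,4-dihydro-2H-chromene-6-carboxamide F2, and MeMgBr (THF, 0 °C) would add once to give the methyl ketone 17, where the route is rejoined.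

2. Step 9. Hydride abstraction at C4 may be slow because of the acetyl group, the phenol ring may be over-oxidised by the quinone, or heating may start electrocyclic opening of the chromene. Fallback: setting out from 17, acetylation (Ac2O, pyridine) would give (2R)-6-acetyl-2-{[(tert-butyldiphenylsilyl)oxy]methyl}-2-methyl-3,4-dihydro-2H-chromen-7-yl acetate F3. Radical benzylic bromination (NBS, AIBN, PhCF3, 80 °C) would give (2R,4RS)-6-acetyl-4-bromo-2-{[(tert-butyldiphenylsilyl)oxy]methyl}-2-methyl-3,4-dihydro-2H-chromen-7-yl acetate F4, and dehydrobromination with DBU (THF, rt) would give (2R)-6-acetyl-2-{[(tert-butyldiphenylsilyl)oxy]methyl}-2-methyl-2H-chromen-7-yl acetate F5. Methanolysis of the aryl acetate (K2CO3, MeOH, 0 °C) returns to 18.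

3. Step 12. Competing acylation of the C7 phenol, or sluggish acylation of the neopentyl-type primary alcohol by the conjugated acid, may lead to mixtures. Fallback: setting out from 19, heating with 2,2-dimethyl-1,3-dioxane-4,6-dione (Meldrum's acid; PhMe, 90 °C), which acylates aliphatic alcohols under neutral conditions, should give 3-{[(2R)-6-acetyl-7-hydroxy-2-methyl-2H-chromen-2-yl]methoxy}-3-oxopropanoic acid F6. Knoevenagel–Doebner condensation of this half-ester with vanillin (pyridine, piperidine cat., 60 °C) would build the (E)-feruloyl double bond with decarboxylation and lead directly to 24, so that 22, 23 and step 13 are bypassed.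

Further compounds
F1 | step 8 | methyl (2R)-2-{[(tert-butyldiphenylsilyl)oxy]methyl}-7-hydroxy-2-methyl-3,4-dihydro-2H-chromene-6-carboxylate | CC(C)(C)[Si](c1ccccc1)(c1ccccc1)OC[C@@]1(C)CCc2cc(C(=O)OC)c(O)cc2O1
F2 | step 8 | (2R)-2-{[(tert-butyldiphenylsilyl)oxy]methyl}-7-hydroxy-N-methoxy-N,2-dimethyl-3,4-dihydro-2H-chromene-6-carboxamide | CC(C)(C)[Si](c1ccccc1)(c1ccccc1)OC[C@@]1(C)CCc2cc(C(=O)N(C)OC)c(O)cc2O1
F3 | step 9 | (2R)-6-acetyl-2-{[(tert-butyldiphenylsilyl)oxy]methyl}-2-methyl-3,4-dihydro-2H-chromen-7-yl acetate | CC(C)(C)[Si](c1ccccc1)(c1ccccc1)OC[C@@]1(C)CCc2cc(C(C)=O)c(OC(C)=O)cc2O1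
F4 | step 9 | (2R,4RS)-6-acetyl-4-bromo-2-{[(tert-butyldiphenylsilyl)oxy]methyl}-2-methyl-3,4-dihydro-2H-chromen-7-yl acetate | CC(C)(C)[Si](c1ccccc1)(c1ccccc1)OC[C@@]1(C)CC(Br)c2cc(C(C)=O)c(OC(C)=O)cc2O1
F5 | step 9 | (2R)-6-acetyl-2-{[(tert-butyldiphenylsilyl)oxy]methyl}-2-methyl-2H-chromen-7-yl acetate | CC(C)(C)[Si](c1ccccc1)(c1ccccc1)OC[C@@]1(C)C=Cc2cc(C(C)=O)c(OC(C)=O)cc2O1
F6 | step 12 | 3-{[(2R)-6-acetyl-7-hydroxy-2-methyl-2H-chromen-2-yl]methoxy}-3-oxopropanoic acid | OC(=O)CC(=O)OC[C@@]1(C)C=Cc2cc(C(C)=O)c(O)cc2O1
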